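The leftover of a reaction is where I start: target that the solution can't hold should lie in the flask as solid product.

solid substrate 1.1 M; solid reagent 1.16 M; time 40 s

* target and solid product and idle adduct together at 40 s, in percent of the solid substrate charged
* the change that raises the amount of target and solid product and idle adduct together at 40 s, in percent of the solid substrate charged most ("none" if none brings more than 2 percentage points) (Tuesday's / Wednesday's / Sunday's / Thursday's / none)
* amount of target and solid product and idle adduct together at 40 s, in percent of the solid substrate charged, after Thursday's

- Tuesday's: doubling the solubility in step 4, all else as stated
- Wednesday's: doubling the dissolution coefficient of step 3, all else as stated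
- Sunday's: doubling the solubility in step 3, all else as stated
- Thursday's: doubling the solubility in step 1, all else as stated

- target is meant together with its solid product and idle adduct
- solid, in amounts per volume of the solution: solid substrate, solid product, solid reagent
- at the start none of the solid substrate is in solution
- at the start none of the solid reagent is in solution
- run time (flask): 40 s

    solid substrate ⇌ dissolved substrate, rate k1*(cs1 - [dissolved substrate]) while solid is left; crystals form when [dissolved substrate] > cs1 (cs1 = 0.68 M, k1 = 0.067 s⁻¹)
    dissolved substrate + partner → target (k2 = 0.096 L mol⁻¹ s⁻¹)
    solid product ⇌ target, rate k3*(cs3 - [target]) while solid is left; crystals form when [target] > cs3 (cs3 = 28 mM, k3 = 4.2 s⁻¹)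
    solid reagent ⇌ partner, rate k4*(cs4 - [partner]) while solid is left; crystals form when [partner] > cs4 (cs4 = 0.64 M, k4 = 0.077 s⁻¹)
    partner + target ⇌ idle adduct, settled at all times (K5 = 33 L mol⁻¹)

Two numbers clash here. Free target stops at its solubility of 28 mM, which is 2.55% of the solid substrate charged, yet partner ties target up as idle adduct with a constant of 33 L mol⁻¹.

I take the fast adduct balance as held at every moment. At the edge of crystallising, idle adduct equals this constant times the solubility of target times the free partner. Each mole of free partner therefore carries 0.924 mole of target as idle adduct, and I call this the carrying number. The holding limit is then the solubility of target plus the carrying number times the free partner.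

Partner dissolves towards 0.64 M, while the reaction and the adduct both draw on it, and I guess it at 0.320 M, half of that solubility. The limit comes to 29.4% of the charge, far above the bare solubility. By my reckoning, solid product appears once target in all its forms passes that share. The reckoning tells where target lies; it doesn't say how much is made, so I give no figure for the answers.

The forecast gives 40%, and 54% after Thursday's, and it picks Tuesday's: “Tuesday's edges Thursday's only narrowly, so that pick is a close call”.

The simulation gives 38.0%, and 53.3% after Thursday's, and the best change is Thursday's. Thursday's brings 15 percentage points, more than the 12 points of Tuesday's. Wednesday's brings 0.083 points and Sunday's −0.34 points. The forecast's two percentages hold within their margin, and its pick does not.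

In the flask at 40.0 s, free partner reads 0.338 M, which puts the holding limit at 31.0%, and 4.47% lies as solid product out of 38.0% of target. The neighbour flask is charged with 0.46 M of solid reagent, 0.418 equiv, which makes it the limiting reagent there. Its free partner reads 0.101 M at 40.0 s, so its limit falls to 11.0%. Of its 23.6% of target, I reckon 12.6% as solid; that neighbour flask holds 11.8% of solid product.

The numbers of this flask were chosen freely, and the outcome is calculated.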